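## The problem

Acredinone A (22) is an achiral 1H-inden-1-one in which every carbon of the five-membered ring is substituted. The labels used throughout are: indenone C1 (C=O), C2, C3; ring A = C3a, C4 (OH), C5 (H), C6 (Me), C7 (OMe), C7a; ring B = the aryl group on C2, with B1 bonded to C2, B2 bearing the ketone C8, B3 (OH), B4 (H), B5 (Me), B6 (OMe); rings D and E = the 2,6-dimethoxyphenyl groups on C3 and C8. A synthesis has to gather five benzene units around the C1–C2–C3 chain, two of them (rings A and B) penta- and hexasubstituted, and must keep two phenols (O4 and the B3 oxygen) distinct from six methyl ethers from the first step on. The target has no stereocentre. The only ones that can arise on the way are C2 and C3 of an indanone, where C3 dictates C2 (trans) through the enolisable C2–H, and both vanish on oxidation to the indenone. The fragile elements are the two hydroquinone monomethyl ether rings (oxidised to quinones once the phenol is free), the indenone as a conjugate acceptor, and the 1,5 relationship of the C1 and C8 carbonyl groups, which lets any intermediate with hydrogen on C2 close to a 2-benzopyrylium ion in strong acid. The crowding at C2 (both ortho positions of ring B are filled) argues against forming the C2–B1 bond late. The enabling feature is the pair C3/C3a. C3 carries ring D, which stabilises a cation strongly and cannot alkylate itself because both of its ortho carbons bear OMe. C3a is the only hydrogen-bearing ortho carbon of the ring A aroyl unit, ortho to O4 and para to the C6 methyl group.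

## Retrosynthesis

**End-game (22 ⇒ 21 ⇒ 20 ⇒ 19).** The two phenols of 22 are released last from the diacetate 21. The C2=C3 double bond of 21 is traced to the trans-indanone diacetate 20 by quinone dehydrogenation, and 20 to the diphenol indanone 19 by acetylation. The acetates are introduced only for the oxidation, because free p-methoxyphenol rings would not survive a high-potential quinone. No skeletal bond is cut here. The price is two protecting-group steps, accepted because the ring-forming step delivers the indanone oxidation level.

**Key cut, C3–C3a (19 ⇒ 18).** Opening the five-membered ring between C3 and C3a gives the acyclic α-aryl chalcone 18, in which C1 carries ring A, C2 ring B and C3 ring D. The neighbouring cuts are weaker: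
- C1–C7a (acylation of ring A by a triarylacrylic acid) needs a defined alkene geometry and attack at a carbon flanked by OMe.
- C2–B1 (coupling of a 2-haloindenone with a ring B metal species) would join two tetra-ortho-substituted partners.
- C2=C3 (aldol closure) needs a 1,3-diaryl-1,3-dione whose assembly is no simpler.

The C3–C3a cut leads to a precursor that falls apart into three simple pieces by carbonyl chemistry. The forward reaction asks for a nucleophilic C3a. For that reason the C4 oxygen is a free hydroxyl in 18 and not an ester: an acyloxy group would leave C3a hardly more reactive than a toluene carbon, whereas the hydroxyl makes it a phenol ortho position.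

**C2=C3 (18 ⇒ 17 ⇒ 15 + 16).** The diphenol 18 comes from its bis(methoxymethyl) ether 17, and the alkene of 17 from condensation of the deoxybenzoin 15 with 2,6-dimethoxybenzaldehyde (16). The acetal protecting groups are kept through the condensation for two reasons: free phenols would interfere with it, and 15, which still has hydrogen on C2, must not meet the acid needed to remove them. Once C2 is an alkene carbon the 1,5-diketone can no longer aromatise, so deprotection is safe at the stage of 17. The condensation must be run under a weakly acidic amine buffer that leaves the acetals intact.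

**C1–C2 (15 ⇒ 13 + 7).** Cutting between the carbonyl C1 and the methylene C2 gives the ring B benzophenone 13 and the ring A N-methoxy-N-methylamide 7. The B1 methyl group of 13 is the latent C2: it is ortho to the C8 carbonyl, so a hindered lithium amide should convert it to the dienolate 14, which is acylated once by 7. This puts the C2–B1 bond into a starting material rather than into a coupling step. It also brings in ring E before the fragments are joined.

**Ring B (13 ⇒ 10 + 11; 10 ⇒ 9 ⇒ 8).** The B2–C8 bond is cut to the aryllithium 12 and 2,6-dimethoxybenzoyl chloride (11). The arene 10 is symmetric, so directed metalation beside its acetal oxygen can give only one aryllithium. Its two oxygen functions are told apart by sterics in 2,6-dimethylhydroquinone (8): the open hydroxyl takes the acetal (9) and the flanked one is then methylated (10).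

**Ring A (7 ⇒ 5 ⇒ 4 ⇒ 2 ⇒ 1).** The amide carbon of 7 replaces the bromine of 5 through the aryllithium 6. The C4 oxygen of 4 is introduced into the anisole 2 by sterically governed C–H borylation (boronate 3) and oxidation, and 2 is the methyl ether of 2-bromo-6-methylphenol (1). Rings A and B carry the same sequence OMe, Me, H, OH, but ring A has its acyl carbon beside OMe and ring B has it beside OH. This is why the two rings start from different materials.

## Roads not taken

**Alternative 1:** The cut removes ring B, breaking B6–B1, B2–B3 and B3–B4. In the forward direction the alkynyl indenone A2 (alkyne B1≡B2 on C2, C8 as a silyl-protected carbinol) would be heated with the chromium carbene complex A3, (CO)5Cr=C(OMe)C(Me)=CH2 (zerovalent chromium), in a Dötz benzannulation to give the phenol A1.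
- Merits: the hexasubstituted ring B is made in one step, and its two oxygens arrive already differentiated (OMe from the carbene, free OH from CO). This is cleaner than the selective protection of 8 in the chosen plan.
- Weak points: the alkyne of A2 bears two bulky groups of similar size, so the regiochemistry that places the C8 carbinol beside the new hydroxyl is not secured. The alkyne is conjugated to the indenone and therefore electron-poor. The complex A3 is stoichiometric in chromium. C8 must afterwards be desilylated and oxidised.
- Comparison: the indenone ring of A2 still has to be made by some other ring closure, so the problem of the five-membered ring is moved and not solved. The chosen plan sets fixed, sterically and electronically dictated regiochemistry in every ring-functionalising step against the built-in oxygen differentiation of A1.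

**Alternative 2:** The cut removes both rings A and B (C4–C3a, C7–C7a, B3–B2, B6–B1). In the forward direction the open-chain bis-ynone A5 would take up two molecules of the silyloxyfuran A6 in Diels–Alder additions, and opening of the oxabridges would give the bis-aryl ketone A4.
- Merits: both crowded rings come from one acyclic precursor, the regiochemistry follows the normal polarity of a 2-silyloxyfuran with an ynone, and each new ring emerges with one silylated and one free oxygen. That is exactly the differentiation needed, and better than anything in the chosen plan.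
- Weak points: A5 has a methylene group between an alkyne and a carbinol carbon and is prone to allene formation. Two cycloadditions must both proceed on one molecule. A4 is still far from the target: the free phenols need methylation, C1 needs oxidation, the five-membered ring must be closed by aldol condensation of C2 onto the C3 ketone, and the silyl groups must be removed.
- Comparison: the step count after the key step is at least as long as the whole second half of the chosen route. The chosen plan brings rings A and B in as stable aromatic building blocks and spends its key step on the ring that actually defines the indenone.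

**Alternative 3:** The cut breaks C2–B1 and C3–C3a together. In the forward direction the ring B diazonium salt A9 would be reduced by a ruthenium polypyridyl photocatalyst under visible light to the B1 aryl radical. This adds to C2 of the propynone A8, and the resulting C3 vinyl radical closes onto C3a to give acredinone A diacetate A7 (identical with 21).
- Merits: this is the most convergent road and it delivers the indenone oxidation level directly, so the dehydrogenation of the chosen plan (step 13) would be unnecessary. In this respect it is better.
- Weak points: the B1 radical is flanked by OMe and by the aroyl group. It can abstract hydrogen from the neighbouring methoxy group or attack ring E through the ortho carbonyl (Pschorr-type closure) before it finds the hindered alkyne. Addition must occur at C2 and not at C3. The diazonium salt A9 requires a hexasubstituted aniline that is harder to reach than 13.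
- Comparison: against the shorter end-game of A7 the chosen plan sets a closed-shell ring closure whose regiochemistry is fixed by the substitution of ring A, and fragments that are each available in three or four steps.

Key step: step 11

Assumptions on the chemistry:
- Acredinone A has no stereocentre and its hindered aryl axes are taken as freely rotating, so all chiral intermediates are racemic.
- The alkene of 17 and 18 is drawn E (ring D trans to the C1 carbonyl). The Z isomer would serve equally, because both give the same cation in step 11.

## Route

**Step 1**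
Reactants: 1 2-bromo-6-methylphenol
Product: 2 1-bromo-2-methoxy-3-methylbenzene
Conditions: MeI, K2CO3, acetone, reflux
Reagents that add atoms: iodomethane, CI
Why: Williamson O-methylation of the phenoxide; the phenol oxygen is the only nucleophilic site.

**Step 2**
Reactants: 2 1-bromo-2-methoxy-3-methylbenzene
Product: 4 3-bromo-4-methoxy-5-methylphenol, via aryl pinacol boronate 3 (not isolated)
Conditions: [Ir(OMe)(cod)]2 (1.5 mol %), 4,4'-di-tert-butyl-2,2'-bipyridine, B2pin2, THF, 80 °C; then aq H2O2, NaOH, 0 °C
Reagents that add atoms: hydrogen peroxide, OO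
Why: Iridium-catalysed C–H borylation is sterically controlled and should take the only C–H of 2 with no ortho substituent (para to OMe), leaving the C–Br bond intact. Alkaline peroxide then converts the aryl boronate into the phenol in the same flask.

**Step 3**
Reactants: 4 3-bromo-4-methoxy-5-methylphenol
Product: 5 1-bromo-2-methoxy-5-(methoxymethoxy)-3-methylbenzene
Conditions: MOMCl, i-Pr2NEt, CH2Cl2, 0 °C to rt
Reagents that add atoms: chloromethyl methyl ether, COCCl
Why: O-alkylation of the phenol to the methoxymethyl acetal, which tolerates organolithium and amide bases and is later removed by mild acid without touching methyl ethers.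

**Step 4**
Reactants: 5 1-bromo-2-methoxy-5-(methoxymethoxy)-3-methylbenzene
Product: 7 N,2-dimethoxy-5-(methoxymethoxy)-N,3-dimethylbenzamide, via ring A aryllithium 6 (not isolated)
Conditions: n-BuLi, THF, −78 °C; then ClC(O)N(OMe)Me, −78 °C to rt
Reagents that add atoms: N-methoxy-N-methylcarbamoyl chloride, CON(C)C(Cl)=O
Why: Bromine–lithium exchange at −78 °C is faster than any deprotonation. The aryllithium is acylated by the carbamoyl chloride, giving the N-methoxy-N-methylamide in one operation.

**Step 5**
Reactants: 8 2,6-dimethylbenzene-1,4-diol (2,6-dimethylhydroquinone)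
Product: 9 4-(methoxymethoxy)-2,6-dimethylphenol
Conditions: MOMCl (1.05 equiv), i-Pr2NEt, CH2Cl2, 0 °C, argon
Reagents that add atoms: chloromethyl methyl ether, COCCl
Why: Selective mono-alkylation: the 4-hydroxyl is unhindered and slightly more acidic than the 1-hydroxyl flanked by two methyl groups, so one equivalent of electrophile with an amine base should react at the open oxygen.

**Step 6**
Reactants: 9 4-(methoxymethoxy)-2,6-dimethylphenol
Product: 10 2-methoxy-5-(methoxymethoxy)-1,3-dimethylbenzene
Conditions: MeI, K2CO3, DMF, 40 °C
Reagents that add atoms: iodomethane, CI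
Why: Williamson methylation of the remaining hindered phenol. The product is symmetric, which removes any regiochemical question from step 7.

**Step 7**
Reactants: 10 2-methoxy-5-(methoxymethoxy)-1,3-dimethylbenzene; 11 2,6-dimethoxybenzoyl chloride
Product: 13 (2,6-dimethoxyphenyl)[3-methoxy-6-(methoxymethoxy)-2,4-dimethylphenyl]methanone, via ring B aryllithium 12 (not isolated)
Conditions: n-BuLi, TMEDA, THF, 0 °C; then added to 11 in THF, −78 °C to rt
Reagents that add atoms: none
Why: Directed ortho-metalation beside the acetal oxygen; the two ortho C–H positions of 10 are equivalent and the methoxy group has no ortho hydrogen. Acylation of the aryllithium by the acid chloride stops at the ketone, because a tetra-ortho-substituted benzophenone cannot accept a second hindered aryllithium.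

**Step 8**
Reactants: 13 (2,6-dimethoxyphenyl)[3-methoxy-6-(methoxymethoxy)-2,4-dimethylphenyl]methanone; 7 N,2-dimethoxy-5-(methoxymethoxy)-N,3-dimethylbenzamide
Product: 15 2-[2-(2,6-dimethoxybenzoyl)-6-methoxy-3-(methoxymethoxy)-5-methylphenyl]-1-[2-methoxy-5-(methoxymethoxy)-3-methylphenyl]ethan-1-one, via lithium dienolate 14 (not isolated)
Conditions: lithium 2,2,6,6-tetramethylpiperidide (from n-BuLi and the amine), THF, −78 °C; then 7, −78 to −20 °C; AcOH quench at −78 °C
Reagents that add atoms: none
Why: Lateral (benzylic) lithiation of an ortho-methyl diaryl ketone without α-hydrogen: only the B1 methyl group is conjugated with the C8 carbonyl, and the tetramethylpiperidide base cannot transfer hydride to the ketone. The N-methoxy-N-methylamide gives a chelated tetrahedral adduct that holds until the quench, so the acylation stops at the ketone and the acidic product does not protonate 14. The weak-acid quench avoids closure of the 1,5-diketone to a benzopyrylium ion.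

**Step 9**
Reactants: 15 the deoxybenzoin from step 8; 16 2,6-dimethoxybenzaldehyde
Product: 17 (E)-2-[2-(2,6-dimethoxybenzoyl)-6-methoxy-3-(methoxymethoxy)-5-methylphenyl]-3-(2,6-dimethoxyphenyl)-1-[2-methoxy-5-(methoxymethoxy)-3-methylphenyl]prop-2-en-1-one
Conditions: piperidine, AcOH, toluene, reflux, azeotropic removal of water
Reagents that add atoms: none
Why: Knoevenagel-type condensation of a deoxybenzoin with an aryl aldehyde through the piperidinium ion. The C2 methylene is activated by the C1 carbonyl and by the acyl-substituted ring B, and removal of water drives the reaction to the conjugated enone. The buffered amine conditions leave the acetals intact, which a titanium or boron Lewis acid would not.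

**Step 10**
Reactants: 17 the bis(methoxymethyl) chalcone from step 9
Product: 18 (E)-2-[2-(2,6-dimethoxybenzoyl)-3-hydroxy-6-methoxy-5-methylphenyl]-3-(2,6-dimethoxyphenyl)-1-(5-hydroxy-2-methoxy-3-methylphenyl)prop-2-en-1-one
Conditions: 3 M aq HCl, MeOH/THF, 45 °C
Reagents that add atoms: none
Why: Acid-catalysed acetal exchange with methanol frees both phenols. C2 now carries no hydrogen, so the 1,5-diketone cannot aromatise to a benzopyrylium ion, and any conjugate addition of methanol at C3 is reversible and would lead to the same cation in step 11.

**Step 11 (key step)**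
Reactants: 18 the diphenol α-aryl chalcone from step 10
Product: 19 (2R*,3S*)-2-[2-(2,6-dimethoxybenzoyl)-3-hydroxy-6-methoxy-5-methylphenyl]-3-(2,6-dimethoxyphenyl)-4-hydroxy-7-methoxy-6-methyl-2,3-dihydro-1H-inden-1-one (trans, racemic)
Conditions: BF3·OEt2 (5 equiv), ClCH2CH2Cl, 60 °C
Reagents that add atoms: none
Why: Nazarov cyclisation of an α-aryl aryl vinyl ketone, a known route from α-aryl chalcones to 2,3-diarylindan-1-ones. BF3 binds the C1 carbonyl and gives the 1-oxypentadienyl cation C3–C2–C1–C7a–C3a, whose C3 end is stabilised by ring D. The five-membered ring closes by thermally allowed conrotatory 4π electrocyclisation of this cation onto C3a (in Friedel–Crafts terms a 5-endo alkylation of ring A), and loss of the C3a proton restores ring A. C3 is set in the ring closure without facial bias (racemate); C2 is set when the boron enolate is protonated on the face away from ring D and, being enolisable, settles to the trans isomer under the acidic conditions. Regioselectivity: C3a is the only ortho carbon of the aroyl ring that bears hydrogen (C7 has OMe), and ring D cannot attack its own cation because both its ortho carbons carry OMe. Reactivity: the free C4 hydroxyl makes C3a a phenol ortho carbon that is also para to the C6 methyl group, which is the reason the phenols are unmasked before this step and acylated only after it. Chemoselectivity: capture of the C3 cation by the C8 carbonyl oxygen gives a six-membered oxocarbenium ion that can reopen, and the hydrogen bond (or BF2 chelate) from the B3 hydroxyl lowers the nucleophilicity of that oxygen; either alkene isomer of 18 reaches the same cation.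

**Step 12**
Reactants: 19 the trans-indanone diphenol from step 11
Product: 20 (2R*,3S*)-4-acetoxy-2-[3-acetoxy-2-(2,6-dimethoxybenzoyl)-6-methoxy-5-methylphenyl]-3-(2,6-dimethoxyphenyl)-7-methoxy-6-methyl-2,3-dihydro-1H-inden-1-one (trans, racemic)
Conditions: Ac2O, pyridine, DMAP (cat.), CH2Cl2, rt
Reagents that add atoms: acetic anhydride, CC(=O)OC(C)=O
Why: DMAP-catalysed O-acylation of both phenols, including the hydrogen-bonded B3 hydroxyl. The acetates lower the oxidation potential of the two hydroquinone monoether rings so that they survive step 13.

**Step 13**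
Reactants: 20 the trans-indanone diacetate from step 12
Product: 21 4-acetoxy-2-[3-acetoxy-2-(2,6-dimethoxybenzoyl)-6-methoxy-5-methylphenyl]-3-(2,6-dimethoxyphenyl)-7-methoxy-6-methyl-1H-inden-1-one (acredinone A diacetate)
Conditions: DDQ, 1,4-dioxane, 100 °C
Reagents that add atoms: none
Why: Quinone dehydrogenation of a ketone through its enol: DDQ abstracts hydride from the doubly benzylic C3–H and the resulting oxocarbenium ion loses a proton to give the conjugated indenone. Both stereocentres are erased here.

**Step 14**
Reactants: 21 acredinone A diacetate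
Product: 22 acredinone A
Conditions: K2CO3, MeOH, 0 °C to rt, argon; then aq NH4Cl
Reagents that add atoms: none
Why: Base-catalysed methanolysis of the two aryl acetates; methyl ethers and ketones are inert, and addition of methoxide to the fully substituted C3 is reversible. Exclusion of air protects the phenolates, which are hydroquinone monoethers.

## Compound list

1 | 2-bromo-6-methylphenol | Cc1cccc(Br)c1O | starting material
2 | 1-bromo-2-methoxy-3-methylbenzene | COc1c(C)cccc1Br | intermediate
3 | 2-(3-bromo-4-methoxy-5-methylphenyl)-4,4,5,5-tetramethyl-1,3,2-dioxaborolane (not isolated) | COc1c(C)cc(B2OC(C)(C)C(C)(C)O2)cc1Br | intermediate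
4 | 3-bromo-4-methoxy-5-methylphenol | COc1c(C)cc(O)cc1Br | intermediate
5 | 1-bromo-2-methoxy-5-(methoxymethoxy)-3-methylbenzene | COCOc1cc(C)c(OC)c(Br)c1 | intermediate
6 | [2-methoxy-5-(methoxymethoxy)-3-methylphenyl]lithium (not isolated) | [Li]c1cc(OCOC)cc(C)c1OC | intermediate
7 | N,2-dimethoxy-5-(methoxymethoxy)-N,3-dimethylbenzamide | CON(C)C(=O)c1cc(OCOC)cc(C)c1OC | intermediate
8 | 2,6-dimethylbenzene-1,4-diol (2,6-dimethylhydroquinone) | Cc1cc(O)cc(C)c1O | starting material
9 | 4-(methoxymethoxy)-2,6-dimethylphenol | COCOc1cc(C)c(O)c(C)c1 | intermediate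
10 | 2-methoxy-5-(methoxymethoxy)-1,3-dimethylbenzene | COCOc1cc(C)c(OC)c(C)c1 | intermediate
11 | 2,6-dimethoxybenzoyl chloride | COc1cccc(OC)c1C(Cl)=O | starting material
12 | [3-methoxy-6-(methoxymethoxy)-2,4-dimethylphenyl]lithium (not isolated) | [Li]c1c(C)c(OC)c(C)cc1OCOC | intermediate
13 | (2,6-dimethoxyphenyl)[3-methoxy-6-(methoxymethoxy)-2,4-dimethylphenyl]methanone | COCOc1cc(C)c(OC)c(C)c1C(=O)c1c(OC)cccc1OC | intermediate
14 | lithium (2,6-dimethoxyphenyl)[3-methoxy-6-(methoxymethoxy)-4-methyl-2-methylidenecyclohexa-3,5-dien-1-ylidene]methanolate (not isolated) | [Li]OC(c1c(OC)cccc1OC)=C1C(OCOC)=CC(C)=C(OC)C1=C | intermediate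
15 | 2-[2-(2,6-dimethoxybenzoyl)-6-methoxy-3-(methoxymethoxy)-5-methylphenyl]-1-[2-methoxy-5-(methoxymethoxy)-3-methylphenyl]ethan-1-one | COCOc1cc(C)c(OC)c(CC(=O)c2cc(OCOC)cc(C)c2OC)c1C(=O)c1c(OC)cccc1OC | intermediate
16 | 2,6-dimethoxybenzaldehyde | COc1cccc(OC)c1C=O | starting material
17 | (E)-2-[2-(2,6-dimethoxybenzoyl)-6-methoxy-3-(methoxymethoxy)-5-methylphenyl]-3-(2,6-dimethoxyphenyl)-1-[2-methoxy-5-(methoxymethoxy)-3-methylphenyl]prop-2-en-1-one | O=C(c1cc(OCOC)cc(C)c1OC)/C(c1c(OC)c(C)cc(OCOC)c1C(=O)c1c(OC)cccc1OC)=C/c1c(OC)cccc1OC | intermediate
18 | (E)-2-[2-(2,6-dimethoxybenzoyl)-3-hydroxy-6-methoxy-5-methylphenyl]-3-(2,6-dimethoxyphenyl)-1-(5-hydroxy-2-methoxy-3-methylphenyl)prop-2-en-1-one | O=C(c1cc(O)cc(C)c1OC)/C(c1c(OC)c(C)cc(O)c1C(=O)c1c(OC)cccc1OC)=C/c1c(OC)cccc1OC | intermediate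
19 | (2R*,3S*)-2-[2-(2,6-dimethoxybenzoyl)-3-hydroxy-6-methoxy-5-methylphenyl]-3-(2,6-dimethoxyphenyl)-4-hydroxy-7-methoxy-6-methyl-2,3-dihydro-1H-inden-1-one (trans, racemic, one enantiomer drawn) | O=C1[C@@H](c2c(OC)c(C)cc(O)c2C(=O)c2c(OC)cccc2OC)[C@H](c2c(OC)cccc2OC)c2c(O)cc(C)c(OC)c21 | intermediate
20 | (2R*,3S*)-4-acetoxy-2-[3-acetoxy-2-(2,6-dimethoxybenzoyl)-6-methoxy-5-methylphenyl]-3-(2,6-dimethoxyphenyl)-7-methoxy-6-methyl-2,3-dihydro-1H-inden-1-one (trans, racemic, one enantiomer drawn) | O=C1[C@@H](c2c(OC)c(C)cc(OC(C)=O)c2C(=O)c2c(OC)cccc2OC)[C@H](c2c(OC)cccc2OC)c2c(OC(C)=O)cc(C)c(OC)c21 | intermediate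
21 | 4-acetoxy-2-[3-acetoxy-2-(2,6-dimethoxybenzoyl)-6-methoxy-5-methylphenyl]-3-(2,6-dimethoxyphenyl)-7-methoxy-6-methyl-1H-inden-1-one (acredinone A diacetate) | O=C1C(c2c(OC)c(C)cc(OC(C)=O)c2C(=O)c2c(OC)cccc2OC)=C(c2c(OC)cccc2OC)c2c(OC(C)=O)cc(C)c(OC)c21 | intermediate
22 | acredinone A, 2-[2-(2,6-dimethoxybenzoyl)-3-hydroxy-6-methoxy-5-methylphenyl]-3-(2,6-dimethoxyphenyl)-4-hydroxy-7-methoxy-6-methyl-1H-inden-1-one | COc1cccc(OC)c1C(=O)c1c(O)cc(C)c(OC)c1C1=C(c2c(OC)cccc2OC)c2c(O)cc(C)c(OC)c2C1=O | target

## Step count and least certain steps

Total: 14 steps. Longest linear sequence: 11 steps (1 to 22 through steps 1–4 and 8–14). The ring B branch (steps 5–7) adds 3 steps and joins at step 8.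

**Step 11 (key step).** The most likely failure is that carbon–carbon bond formation is too slow. The C3 cation is strongly stabilised by ring D and crowded, so that capture at the C8 carbonyl oxygen, or intermolecular alkylation of the phenol rings, could win over closure onto C3a.

Fallback, from 17, returning at 22: the ring is closed through an allyl cation that no longer has a deactivating carbonyl on ring A, and the ketone is restored afterwards.
- Luche reduction (NaBH4, CeCl3·7H2O, MeOH) of the C1 carbonyl of 17 should give the allylic alcohol (E)-2-[2-(2,6-dimethoxybenzoyl)-6-methoxy-3-(methoxymethoxy)-5-methylphenyl]-3-(2,6-dimethoxyphenyl)-1-[2-methoxy-5-(methoxymethoxy)-3-methylphenyl]prop-2-en-1-ol F1. The tetra-ortho-substituted C8 ketone is too hindered to be reduced.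
- Catalytic p-toluenesulfonic acid ionises F1 to the 1,3-diarylallyl cation, which alkylates C3a (the known cyclisation of 1,3-diarylallyl alcohols to indenes) to give {2-[1-(2,6-dimethoxyphenyl)-4-methoxy-7-(methoxymethoxy)-5-methyl-1H-inden-2-yl]-3-methoxy-6-(methoxymethoxy)-4-methylphenyl}(2,6-dimethoxyphenyl)methanone F2.
- Base-mediated autoxidation (DBU, O2, DMSO), as used to turn indenes and fluorenes into indenones and fluorenones, deprotonates the doubly benzylic C3–H and oxygenates C1 to give acredinone A bis(methoxymethyl) ether F3.
- Aqueous HCl in methanol then gives 22.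

**Step 8.** The deprotonation may fail or go astray. The C8 carbonyl is twisted out of the plane of ring B and may acidify the B1 methyl group too little, and the base may instead metalate a ring position. The 1,5-diketone product may also cyclise during work-up.

Fallback, from 10 (through the aryllithium 12), returning at 15: the benzylic anion is made from an ester, and ring E is added last.
- 12 is quenched with methyl chloroformate to give methyl 3-methoxy-6-(methoxymethoxy)-2,4-dimethylbenzoate F4.
- Ester-directed lateral lithiation of F4 with LDA and acylation with 7 gives methyl 3-methoxy-2-{2-[2-methoxy-5-(methoxymethoxy)-3-methylphenyl]-2-oxoethyl}-6-(methoxymethoxy)-4-methylbenzoate F5.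
- DBU closes F5 to the isocoumarin 5-methoxy-3-[2-methoxy-5-(methoxymethoxy)-3-methylphenyl]-8-(methoxymethoxy)-6-methyl-1H-isochromen-1-one F6.
- (2,6-Dimethoxyphenyl)lithium F7, made from commercial 1,3-dimethoxybenzene and n-BuLi, adds to the lactone carbonyl of F6. The ring opens to the enolate of 15, which is protonated with acetic acid.

**Step 9.** The condensation may stall for steric reasons, since both partners are di-ortho-substituted. The 1,5-diketone may also be diverted to an isochromene during long heating in the amine/acid buffer.

Fallback, from 15, returning at 17: a stepwise aldol addition and elimination.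
- The lithium enolate of 15 (LiHMDS, THF, −78 °C) is added to 16 and quenched cold to give the aldol 2-[2-(2,6-dimethoxybenzoyl)-6-methoxy-3-(methoxymethoxy)-5-methylphenyl]-3-(2,6-dimethoxyphenyl)-3-hydroxy-1-[2-methoxy-5-(methoxymethoxy)-3-methylphenyl]propan-1-one F8.
- MsCl and Et3N convert F8 into the corresponding 3-(methylsulfonyl)oxy ketone F9, which is not expected to be isolable and loses methanesulfonic acid on addition of DBU to give 17.

**Step 13.** Hydride abstraction from the crowded C3–H may be slow. The oxidant may then attack the benzylic methyl groups of the anisole rings or the electron-rich ring D.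

Fallback, from 20, returning at 21: Saegusa–Ito oxidation.
- TMSOTf and Et3N convert 20 into the silyl enol ether 2-[3-acetoxy-2-(2,6-dimethoxybenzoyl)-6-methoxy-5-methylphenyl]-1-(2,6-dimethoxyphenyl)-4-methoxy-5-methyl-3-(trimethylsilyloxy)-1H-inden-7-yl acetate F10.
- Pd(OAc)2 in MeCN dehydrosilylates F10 to 21. Palladium adds to C2 on the face away from ring D, which places it syn to the C3 hydrogen as required for β-hydride elimination.

## Further compounds

F1 | step 11 | (E)-2-[2-(2,6-dimethoxybenzoyl)-6-methoxy-3-(methoxymethoxy)-5-methylphenyl]-3-(2,6-dimethoxyphenyl)-1-[2-methoxy-5-(methoxymethoxy)-3-methylphenyl]prop-2-en-1-ol (racemic, one enantiomer drawn) | O[C@H](c1cc(OCOC)cc(C)c1OC)/C(c1c(OC)c(C)cc(OCOC)c1C(=O)c1c(OC)cccc1OC)=C/c1c(OC)cccc1OC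
F2 | step 11 | {2-[1-(2,6-dimethoxyphenyl)-4-methoxy-7-(methoxymethoxy)-5-methyl-1H-inden-2-yl]-3-methoxy-6-(methoxymethoxy)-4-methylphenyl}(2,6-dimethoxyphenyl)methanone (racemic, one enantiomer drawn) | COCOc1cc(C)c(OC)c2c1[C@H](c1c(OC)cccc1OC)C(c1c(OC)c(C)cc(OCOC)c1C(=O)c1c(OC)cccc1OC)=C2
F3 | step 11 | acredinone A bis(methoxymethyl) ether | O=C1C(c2c(OC)c(C)cc(OCOC)c2C(=O)c2c(OC)cccc2OC)=C(c2c(OC)cccc2OC)c2c(OCOC)cc(C)c(OC)c21
F4 | step 8 | methyl 3-methoxy-6-(methoxymethoxy)-2,4-dimethylbenzoate | COCOc1cc(C)c(OC)c(C)c1C(=O)OC
F5 | step 8 | methyl 3-methoxy-2-{2-[2-methoxy-5-(methoxymethoxy)-3-methylphenyl]-2-oxoethyl}-6-(methoxymethoxy)-4-methylbenzoate | COCOc1cc(C)c(OC)c(CC(=O)c2cc(OCOC)cc(C)c2OC)c1C(=O)OC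
F6 | step 8 | 5-methoxy-3-[2-methoxy-5-(methoxymethoxy)-3-methylphenyl]-8-(methoxymethoxy)-6-methyl-1H-isochromen-1-one | COCOc1cc(C)c(OC)c2C=C(c3cc(OCOC)cc(C)c3OC)OC(=O)c12
F7 | step 8 | (2,6-dimethoxyphenyl)lithium | [Li]c1c(OC)cccc1OC
F8 | step 9 | 2-[2-(2,6-dimethoxybenzoyl)-6-methoxy-3-(methoxymethoxy)-5-methylphenyl]-3-(2,6-dimethoxyphenyl)-3-hydroxy-1-[2-methoxy-5-(methoxymethoxy)-3-methylphenyl]propan-1-one (mixture of racemic diastereomers, configuration not defined) | O=C(c1cc(OCOC)cc(C)c1OC)C(c1c(OC)c(C)cc(OCOC)c1C(=O)c1c(OC)cccc1OC)C(O)c1c(OC)cccc1OC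
F9 | step 9 | 2-[2-(2,6-dimethoxybenzoyl)-6-methoxy-3-(methoxymethoxy)-5-methylphenyl]-1-(2,6-dimethoxyphenyl)-3-[2-methoxy-5-(methoxymethoxy)-3-methylphenyl]-3-oxopropyl methanesulfonate (mixture of racemic diastereomers, configuration not defined) | O=C(c1cc(OCOC)cc(C)c1OC)C(c1c(OC)c(C)cc(OCOC)c1C(=O)c1c(OC)cccc1OC)C(OS(C)(=O)=O)c1c(OC)cccc1OC
F10 | step 13 | 2-[3-acetoxy-2-(2,6-dimethoxybenzoyl)-6-methoxy-5-methylphenyl]-1-(2,6-dimethoxyphenyl)-4-methoxy-5-methyl-3-(trimethylsilyloxy)-1H-inden-7-yl acetate (racemic, one enantiomer drawn) | C[Si](C)(C)OC1=C(c2c(OC)c(C)cc(OC(C)=O)c2C(=O)c2c(OC)cccc2OC)[C@H](c2c(OC)cccc2OC)c2c(OC(C)=O)cc(C)c(OC)c21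
A1 | alternative 1 | 2-{2-[(tert-butyldimethylsilyloxy)(2,6-dimethoxyphenyl)methyl]-3-hydroxy-6-methoxy-5-methylphenyl}-3-(2,6-dimethoxyphenyl)-7-methoxy-4-(methoxymethoxy)-6-methyl-1H-inden-1-one (racemic, one enantiomer drawn) | O=C1C(c2c(OC)c(C)cc(O)c2[C@H](O[Si](C)(C)C(C)(C)C)c2c(OC)cccc2OC)=C(c2c(OC)cccc2OC)c2c(OCOC)cc(C)c(OC)c21
A2 | alternative 1 | 2-[3-(tert-butyldimethylsilyloxy)-3-(2,6-dimethoxyphenyl)prop-1-yn-1-yl]-3-(2,6-dimethoxyphenyl)-7-methoxy-4-(methoxymethoxy)-6-methyl-1H-inden-1-one (racemic, one enantiomer drawn) | O=C1C(C#C[C@H](O[Si](C)(C)C(C)(C)C)c2c(OC)cccc2OC)=C(c2c(OC)cccc2OC)c2c(OCOC)cc(C)c(OC)c21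
A3 | alternative 1 | pentacarbonyl[methoxy(prop-1-en-2-yl)methylidene]chromium, (CO)5Cr=C(OMe)C(Me)=CH2 | C=C(C)C(OC)=[Cr].[C-]#[O+].[C-]#[O+].[C-]#[O+].[C-]#[O+].[C-]#[O+]
A4 | alternative 2 | open-chain bis-aryl ketone with rings A and B formed, C1 as tert-butyldimethylsilyl-protected carbinol, C2 as CH2 and triisopropylsilyl ethers at O4 and the B3 oxygen (racemic, one enantiomer drawn) | COc1cccc(OC)c1C(=O)c1c(O[Si](C(C)C)(C(C)C)C(C)C)cc(C)c(O)c1[C@H](O[Si](C)(C)C(C)(C)C)Cc1c(O)c(C)cc(O[Si](C(C)C)(C(C)C)C(C)C)c1C(=O)c1c(OC)cccc1OC
A5 | alternative 2 | 4-(tert-butyldimethylsilyloxy)-1,8-bis(2,6-dimethoxyphenyl)octa-2,6-diyne-1,8-dione (racemic, one enantiomer drawn) | COc1cccc(OC)c1C(=O)C#C[C@H](O[Si](C)(C)C(C)(C)C)CC#CC(=O)c1c(OC)cccc1OC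
A6 | alternative 2 | 4-methyl-2-(triisopropylsilyloxy)furan | Cc1coc(O[Si](C(C)C)(C(C)C)C(C)C)c1
A7 | alternative 3 | acredinone A diacetate (identical with 21) | O=C1C(c2c(OC)c(C)cc(OC(C)=O)c2C(=O)c2c(OC)cccc2OC)=C(c2c(OC)cccc2OC)c2c(OC(C)=O)cc(C)c(OC)c21
A8 | alternative 3 | 3-[3-(2,6-dimethoxyphenyl)prop-2-ynoyl]-4-methoxy-5-methylphenyl acetate | CC(=O)Oc1cc(C)c(OC)c(C(=O)C#Cc2c(OC)cccc2OC)c1
A9 | alternative 3 | 3-acetoxy-2-(2,6-dimethoxybenzoyl)-6-methoxy-5-methylbenzenediazonium tetrafluoroborate | CC(=O)Oc1cc(C)c(OC)c([N+]#N)c1C(=O)c1c(OC)cccc1OC.F[B-](F)(F)F
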